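Retrosynthetic overview
1. C14–C15 is made last by a Heck-type C–H alkenylation. The terminal CH2=C15 of an unprotected C21 vinyl-pentaene is "vinylogously acylated" by an unprotected C14-iodotrienone, so no tin, boron or protecting group enters the union.
2. Enabling feature: the C8 ketone is conjugated through C9=C10–C11=C12–C13=C14. C14–I therefore behaves as a vinylogous acyl iodide (fast oxidative addition). After carbopalladation the C15–H is vinylogously alpha to C8=O, which fixes the direction of the elimination.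
3. Left half: C9–C10 by Morita–Baylis–Hillman union of a vinyl ketone with a C6 iodo-dienal. The C19–O laurate and the C9=C10 geometry come from an SN2' Mitsunobu transposition. C7–C8 comes from ene-type acylation of an exocyclic methylene made from (4R,6R)-actinol.
4. Right half: rac-alpha-ionone, C3' oxygen by allylic oxidation and Luche reduction, resolution as the O-methylmandelate, two Horner–Wadsworth–Emmons extensions, then a Wittig methylenation.
5. No ring is formed. Ring A (beta ring, C1–C6) comes from actinol and ring B (epsilon ring, C1'–C6') from alpha-ionone; only alkene position and oxygenation are adjusted.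

Key step: step 17

Remark: carotenoid numbering is used (C19 = CH2O on C9, C20 = CH3 on C13, primed numbers for the epsilon half). All polyenes are handled under argon in the dark.
Assumption: (4R,6R)-actinol, (2E)-pent-2-en-4-yn-1-ol and diethyl [(2E)-3-cyano-2-methylprop-2-enyl]phosphonate are taken as catalogue compounds.

Step 1
Reactants: 1 (4R,6R)-4-hydroxy-2,2,6-trimethylcyclohexan-1-one (actinol)
Product: 2 (4R,6R)-4-(tert-butyldimethylsilyloxy)-2,2,6-trimethylcyclohexan-1-one
Conditions: TBSCl, imidazole, DMF, 23 °C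
Reagents that add atoms: tert-butyldimethylsilyl chloride, CC(C)(C)[Si](C)(C)Cl
Why: Imidazole-promoted silylation of the only hydroxyl group masks O3 against the acid chloride of step 3 and the Mitsunobu reaction of step 7, and touches no stereocentre.

Step 2
Reactants: 2 (4R,6R)-4-(tert-butyldimethylsilyloxy)-2,2,6-trimethylcyclohexan-1-one
Product: 3 tert-butyl(dimethyl){[(1R,5R)-3,3,5-trimethyl-4-methylidenecyclohexyl]oxy}silane
Conditions: MePPh3Br, KOt-Bu, toluene, 90 °C
Reagents that add atoms: methyltriphenylphosphonium bromide, C[P+](c1ccccc1)(c1ccccc1)c1ccccc1.[Br-]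
Why: Wittig methylenation with an alkoxide-generated ylide at raised temperature is the usual answer to hindered 2,2,6-trisubstituted cyclohexanones; epimerisation at the methyl-bearing carbon would be harmless because that centre becomes sp2 in step 3.

Step 3
Reactants: 3 tert-butyl(dimethyl){[(1R,5R)-3,3,5-trimethyl-4-methylidenecyclohexyl]oxy}silane; 4 3-chloropropanoyl chloride
Product: 6 1-[(4R)-4-(tert-butyldimethylsilyloxy)-2,6,6-trimethylcyclohex-1-en-1-yl]but-3-en-2-one, via 2-chloroethyl ketone 5 (not isolated)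
Conditions: EtAlCl2, CH2Cl2, −78 to −20 °C; then Et3N, 0 to 23 °C
Reagents that add atoms: none
Why: In this aliphatic Friedel–Crafts (Kondakov-type, ene-like) acylation the acylium complex attacks the unhindered CH2 terminus (new C7–C8 bond), carbonyl-assisted loss of the ring C5 hydrogen places the alkene at the tetrasubstituted C5=C6 position while EtAlCl2 scavenges HCl, and Et3N then removes HCl (E1cB) to unveil the vinyl ketone; C3 is untouched.

Step 4
Reactants: 7 (2E)-pent-2-en-4-yn-1-ol
Product: 9 (2E,4E)-5-iodo-4-methylpenta-2,4-dien-1-ol, via alkenylalane 8 (not isolated)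
Conditions: AlMe3 (3 equiv), Cp2ZrCl2 (0.25 equiv), CH2Cl2, 0 to 23 °C; then I2, THF, −30 °C
Reagents that add atoms: trimethylaluminium, C[Al](C)C; iodine, II
Why: Zirconium-catalysed carboalumination (Negishi) adds CH3 and Al syn across the terminal alkyne with Al on the terminal carbon, and iodinolysis with retention should give the E-configured C13(CH3)=C14–I unit.

Step 5
Reactants: 9 (2E,4E)-5-iodo-4-methylpenta-2,4-dien-1-ol
Product: 10 (2E,4E)-5-iodo-4-methylpenta-2,4-dienal
Conditions: MnO2, CH2Cl2, 23 °C, dark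
Reagents that add atoms: none
Why: Manganese dioxide oxidation of a primary allylic alcohol stops at the aldehyde and leaves the alkenyl iodide and both alkene geometries intact.

Step 6
Reactants: 6 1-[(4R)-4-(tert-butyldimethylsilyloxy)-2,6,6-trimethylcyclohex-1-en-1-yl]but-3-en-2-one; 10 (2E,4E)-5-iodo-4-methylpenta-2,4-dienal
Product: 11 (5E,7E)-1-[(4R)-4-(tert-butyldimethylsilyloxy)-2,6,6-trimethylcyclohex-1-en-1-yl]-4-hydroxy-8-iodo-7-methyl-3-methylideneocta-5,7-dien-2-one (both C10 epimers)
Conditions: DABCO (0.5 equiv), 1,4-dioxane/H2O, 23 °C, dark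
Reagents that add atoms: none
Why: In this Morita–Baylis–Hillman reaction DABCO adds to C19 of the vinyl ketone, the zwitterionic enolate attacks aldehyde carbon C10 (new C9–C10 bond) and the amine is expelled; the new C10 carbinol centre forms without control and is erased in step 7.

Step 7
Reactants: 11 Baylis–Hillman alcohol (both C10 epimers); 12 dodecanoic acid (lauric acid)
Product: 13 (2E,4E,6E)-2-{[(4R)-4-(tert-butyldimethylsilyloxy)-2,6,6-trimethylcyclohex-1-en-1-yl]acetyl}-7-iodo-6-methylhepta-2,4,6-trien-1-yl dodecanoate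
Conditions: PPh3, DIAD, THF, −20 to 0 °C
Reagents that add atoms: none
Why: This is a Mitsunobu reaction in the SN2' mode known for Baylis–Hillman alcohols, in which the C8 ketone makes C19 a Michael terminus, so laurate should add there as the C10 oxyphosphonium leaves; minimised allylic strain should place C11 trans to C8=O (9E), and both C10 epimers converge.

Step 8
Reactants: 13 silyl-protected left-half iodide
Product: 14 (2E,4E,6E)-2-{[(4R)-4-hydroxy-2,6,6-trimethylcyclohex-1-en-1-yl]acetyl}-7-iodo-6-methylhepta-2,4,6-trien-1-yl dodecanoate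
Conditions: HF·pyridine, pyridine, THF, 0 to 23 °C
Reagents that add atoms: none
Why: Pyridine-buffered fluoride desilylation frees O3 under conditions that spare the allylic laurate, the enone and the alkenyl iodide, with C3 unchanged.

Step 9
Reactants: 15 rac-alpha-ionone; 16 diethyl cyanomethylphosphonate
Product: 17 rac-(2E,4E)-3-methyl-5-(2,6,6-trimethylcyclohex-2-en-1-yl)penta-2,4-dienenitrile
Conditions: NaH, THF, 0 to 23 °C; chromatography (9'E isomer kept)
Reagents that add atoms: none
Why: Horner–Wadsworth–Emmons olefination of the methyl ketone with a weakly basic stabilised anion builds C9'=C10' without moving the ring alkene into conjugation, and the minor 9'Z isomer is removed.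

Step 10
Reactants: 17 rac-C15 nitrile
Product: 18 rac-(2E,4E)-3-methyl-5-(2,6,6-trimethyl-4-oxocyclohex-2-en-1-yl)penta-2,4-dienenitrile
Conditions: t-BuOOH, aq NaOCl, K2CO3, MeCN, 0 °C
Reagents that add atoms: tert-butyl hydroperoxide, CC(C)(C)OO
Why: Radical allylic oxidation by tert-butylperoxyl radicals, precedented on alpha-ionone derivatives, attacks the only unhindered ring allylic CH2 (C3'); the material is still racemic, so the acidified C6' hydrogen of the enone is of no consequence.

Step 11
Reactants: 18 rac-3'-oxo nitrile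
Product: 19 rac-(2E,4E)-5-[(1R*,4R*)-4-hydroxy-2,6,6-trimethylcyclohex-2-en-1-yl]-3-methylpenta-2,4-dienenitrile (3',6'-trans racemate)
Conditions: NaBH4, CeCl3·7H2O, MeOH, −20 °C; chromatography
Reagents that add atoms: none
Why: Luche reduction is 1,2-selective for the ring enone and leaves the dienenitrile alone; the relative configuration C3'/C6' is not fixed by the reagent, so the 3',6'-trans racemate is selected from its cis isomer by chromatography.

Step 12
Reactants: 19 rac-trans hydroxy nitrile; 20 (2S)-2-methoxy-2-phenylacetic acid ((S)-O-methylmandelic acid)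
Product: 21 (1R,4R)-4-[(1E,3E)-4-cyano-3-methylbuta-1,3-dien-1-yl]-3,5,5-trimethylcyclohex-2-en-1-yl (2S)-2-methoxy-2-phenylacetate
Conditions: DCC, DMAP (cat.), CH2Cl2, 0 °C; chromatography
Reagents that add atoms: none
Why: Steglich esterification with an enantiopure acid turns the racemate into two diastereomeric esters that are separated, and the (3'R,6'R) ester is recognised by the phenyl anisotropy model for O-methylmandelates; this classical resolution fixes the absolute configuration of C3' and C6' together.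

Step 13
Reactants: 21 (3'R,6'R)-O-methylmandelate
Product: 23 (2E,4E)-5-[(1R,4R)-4-hydroxy-2,6,6-trimethylcyclohex-2-en-1-yl]-3-methylpenta-2,4-dienal, via N-aluminoimine 22 (not isolated)
Conditions: i-Bu2AlH (4 equiv), CH2Cl2, −78 °C; then aq potassium sodium tartrate, 23 °C
Reagents that add atoms: water, O
Why: Diisobutylaluminium hydride reduction stops at the N-aluminoimine, which hydrolyses to the aldehyde, and the same reagent removes the resolving ester reductively, so no separate deprotection is needed and no stereocentre is touched.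

Step 14
Reactants: 23 C15 hydroxy aldehyde; 24 diethyl [(2E)-3-cyano-2-methylprop-2-en-1-yl]phosphonate
Product: 25 (2E,4E,6E,8E)-9-[(1R,4R)-4-hydroxy-2,6,6-trimethylcyclohex-2-en-1-yl]-3,7-dimethylnona-2,4,6,8-tetraenenitrile
Conditions: LiN(SiMe3)2, THF, −78 to 0 °C; chromatography (all-E isomer kept)
Reagents that add atoms: none
Why: The vinylogous Horner–Wadsworth–Emmons reaction standard in retinoid chemistry builds C11'=C12' with E selectivity, the free hydroxyl only consumes extra base, and any 13'Z isomer is removed.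

Step 15
Reactants: 25 C20 hydroxy nitrile
Product: 27 (2E,4E,6E,8E)-9-[(1R,4R)-4-hydroxy-2,6,6-trimethylcyclohex-2-en-1-yl]-3,7-dimethylnona-2,4,6,8-tetraenal, via N-aluminoimine 26 (not isolated)
Conditions: i-Bu2AlH (2.5 equiv), CH2Cl2, −78 °C; then aq potassium sodium tartrate, 23 °C
Reagents that add atoms: water, O
Why: Partial reduction of the nitrile with diisobutylaluminium hydride followed by imine hydrolysis gives the polyenal directly, so no oxidant ever meets the allylic 3'-hydroxyl group.

Step 16
Reactants: 27 C20 hydroxy aldehyde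
Product: 28 (1R,4R)-4-[(1E,3E,5E,7E)-3,7-dimethyldeca-1,3,5,7,9-pentaen-1-yl]-3,5,5-trimethylcyclohex-2-en-1-ol
Conditions: MePPh3Br, KOt-Bu, THF, 0 °C, dark
Reagents that add atoms: methyltriphenylphosphonium bromide, C[P+](c1ccccc1)(c1ccccc1)c1ccccc1.[Br-]
Why: Wittig methylenation of the unhindered polyenal adds C15 as a terminal CH2 without disturbing the four E alkenes or the two ring stereocentres.

Step 17
Reactants: 14 left-half C14 iodide (free 3-OH); 28 right-half vinyl-pentaene (free 3'-OH)
Product: 29 (3R,3'R,6'R)-19-(dodecanoyloxy)-3,3'-dihydroxy-7,8-dihydro-beta,epsilon-caroten-8-one (CNP0415583.1)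
Conditions: Pd(OAc)2 (10 mol %), Ag2CO3 (1 equiv), DMF, 23 °C, argon, dark
Reagents that add atoms: none
Why: Zerovalent palladium formed in situ inserts with retention into the C14–I bond of 14, which is a vinylogous acyl iodide through C13=C14–C11=C12–C9=C10–C8=O, so oxidative addition at 23 °C should outrun ionisation of the allylic C19 laurate, and Ag2CO3 strips iodide so that the cationic alkenylpalladium binds the only monosubstituted alkene of 28, CH2(15)=CH(15'). Syn carbopalladation puts C14 on the unhindered terminus C15 and palladium on C15', where it rests as an eta-3 polyenyl complex; loss of a C15 hydrogen, which is allylic to palladium and vinylogously alpha to the C8 ketone, restores the alkene in the one direction that merges the two chromophores into the nonaenone. The closest known reaction type is the Heck alkenylation of terminal 1,3-dienes with alkenyl iodides under ligand-free, silver-assisted conditions. The step closes no ring and creates no stereocentre; C3, C3' and C6' are spectators, and C6' should stay intact because silver carbonate consumes the palladium hydride before it can re-add to the chain. The step needs site selectivity for C15 over the four internal chain alkenes and the ring B alkene, E geometry at C15=C15', and retention at C13=C14. These are secured by the steric uniqueness of the vinyl terminus, by syn insertion and syn elimination through the less crowded rotamer, and by stereoretentive oxidative addition, respectively.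

Compound list
1 | (4R,6R)-4-hydroxy-2,2,6-trimethylcyclohexan-1-one (actinol) | CC1(C)C[C@H](O)C[C@@H](C)C1=O | starting material
2 | (4R,6R)-4-(tert-butyldimethylsilyloxy)-2,2,6-trimethylcyclohexan-1-one | CC1(C)C[C@H](O[Si](C)(C)C(C)(C)C)C[C@@H](C)C1=O | intermediate
3 | tert-butyl(dimethyl){[(1R,5R)-3,3,5-trimethyl-4-methylidenecyclohexyl]oxy}silane | CC1(C)C[C@H](O[Si](C)(C)C(C)(C)C)C[C@@H](C)C1=C | intermediate
4 | 3-chloropropanoyl chloride | ClCCC(Cl)=O | starting material
5 | 4-chloro-1-[(4R)-4-(tert-butyldimethylsilyloxy)-2,6,6-trimethylcyclohex-1-en-1-yl]butan-2-one | ClCCC(=O)CC1=C(C)C[C@@H](O[Si](C)(C)C(C)(C)C)CC1(C)C | intermediate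
6 | 1-[(4R)-4-(tert-butyldimethylsilyloxy)-2,6,6-trimethylcyclohex-1-en-1-yl]but-3-en-2-one | C=CC(=O)CC1=C(C)C[C@@H](O[Si](C)(C)C(C)(C)C)CC1(C)C | intermediate
7 | (2E)-pent-2-en-4-yn-1-ol | OC/C=C/C#C | starting material
8 | [(1E,3E)-5-(dimethylalumanyloxy)-2-methylpenta-1,3-dien-1-yl]dimethylalumane | C[Al](C)OC/C=C/C(C)=C/[Al](C)C | intermediate
9 | (2E,4E)-5-iodo-4-methylpenta-2,4-dien-1-ol | OC/C=C/C(C)=C/I | intermediate
10 | (2E,4E)-5-iodo-4-methylpenta-2,4-dienal | O=C/C=C/C(C)=C/I | intermediate
11 | (5E,7E)-1-[(4R)-4-(tert-butyldimethylsilyloxy)-2,6,6-trimethylcyclohex-1-en-1-yl]-4-hydroxy-8-iodo-7-methyl-3-methylideneocta-5,7-dien-2-one (C10 epimers) | C=C(C(O)/C=C/C(C)=C/I)C(=O)CC1=C(C)C[C@@H](O[Si](C)(C)C(C)(C)C)CC1(C)C | intermediate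
12 | dodecanoic acid (lauric acid) | CCCCCCCCCCCC(=O)O | starting material
13 | (2E,4E,6E)-2-{[(4R)-4-(tert-butyldimethylsilyloxy)-2,6,6-trimethylcyclohex-1-en-1-yl]acetyl}-7-iodo-6-methylhepta-2,4,6-trien-1-yl dodecanoate | CCCCCCCCCCCC(=O)OC\C(=C/C=C/C(C)=C/I)C(=O)CC1=C(C)C[C@@H](O[Si](C)(C)C(C)(C)C)CC1(C)C | intermediate
14 | (2E,4E,6E)-2-{[(4R)-4-hydroxy-2,6,6-trimethylcyclohex-1-en-1-yl]acetyl}-7-iodo-6-methylhepta-2,4,6-trien-1-yl dodecanoate | CCCCCCCCCCCC(=O)OC\C(=C/C=C/C(C)=C/I)C(=O)CC1=C(C)C[C@@H](O)CC1(C)C | intermediate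
15 | rac-alpha-ionone, (3E)-4-(2,6,6-trimethylcyclohex-2-en-1-yl)but-3-en-2-one | CC(=O)/C=C/C1C(C)=CCCC1(C)C | starting material
16 | diethyl cyanomethylphosphonate | CCOP(=O)(CC#N)OCC | starting material
17 | rac-(2E,4E)-3-methyl-5-(2,6,6-trimethylcyclohex-2-en-1-yl)penta-2,4-dienenitrile | N#C/C=C(C)/C=C/C1C(C)=CCCC1(C)C | intermediate
18 | rac-(2E,4E)-3-methyl-5-(2,6,6-trimethyl-4-oxocyclohex-2-en-1-yl)penta-2,4-dienenitrile | N#C/C=C(C)/C=C/C1C(C)=CC(=O)CC1(C)C | intermediate
19 | rac-(2E,4E)-5-[(1R*,4R*)-4-hydroxy-2,6,6-trimethylcyclohex-2-en-1-yl]-3-methylpenta-2,4-dienenitrile (racemate, one enantiomer drawn) | N#C/C=C(C)/C=C/[C@H]1C(C)=C[C@H](O)CC1(C)C | intermediate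
20 | (2S)-2-methoxy-2-phenylacetic acid | CO[C@H](C(=O)O)c1ccccc1 | starting material
21 | (1R,4R)-4-[(1E,3E)-4-cyano-3-methylbuta-1,3-dien-1-yl]-3,5,5-trimethylcyclohex-2-en-1-yl (2S)-2-methoxy-2-phenylacetate | N#C/C=C(C)/C=C/[C@H]1C(C)=C[C@H](OC(=O)[C@@H](OC)c2ccccc2)CC1(C)C | intermediate
22 | N,O-bis(diisobutylalumanyl) derivative of the C15 hydroxy aldimine | CC(C)C[Al](CC(C)C)/N=C/C=C(C)/C=C/[C@H]1C(C)=C[C@H](O[Al](CC(C)C)CC(C)C)CC1(C)C | intermediate
23 | (2E,4E)-5-[(1R,4R)-4-hydroxy-2,6,6-trimethylcyclohex-2-en-1-yl]-3-methylpenta-2,4-dienal | O=C/C=C(C)/C=C/[C@H]1C(C)=C[C@H](O)CC1(C)C | intermediate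
24 | diethyl [(2E)-3-cyano-2-methylprop-2-en-1-yl]phosphonate | CCOP(=O)(C/C(C)=C/C#N)OCC | starting material
25 | (2E,4E,6E,8E)-9-[(1R,4R)-4-hydroxy-2,6,6-trimethylcyclohex-2-en-1-yl]-3,7-dimethylnona-2,4,6,8-tetraenenitrile | N#C/C=C(C)/C=C/C=C(C)/C=C/[C@H]1C(C)=C[C@H](O)CC1(C)C | intermediate
26 | N,O-bis(diisobutylalumanyl) derivative of the C20 hydroxy aldimine | CC(C)C[Al](CC(C)C)/N=C/C=C(C)/C=C/C=C(C)/C=C/[C@H]1C(C)=C[C@H](O[Al](CC(C)C)CC(C)C)CC1(C)C | intermediate
27 | (2E,4E,6E,8E)-9-[(1R,4R)-4-hydroxy-2,6,6-trimethylcyclohex-2-en-1-yl]-3,7-dimethylnona-2,4,6,8-tetraenal | O=C/C=C(C)/C=C/C=C(C)/C=C/[C@H]1C(C)=C[C@H](O)CC1(C)C | intermediate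
28 | (1R,4R)-4-[(1E,3E,5E,7E)-3,7-dimethyldeca-1,3,5,7,9-pentaen-1-yl]-3,5,5-trimethylcyclohex-2-en-1-ol | C=C/C=C(C)/C=C/C=C(C)/C=C/[C@H]1C(C)=C[C@H](O)CC1(C)C | intermediate
29 | (3R,3'R,6'R)-19-(dodecanoyloxy)-3,3'-dihydroxy-7,8-dihydro-beta,epsilon-caroten-8-one (CNP0415583.1) | CCCCCCCCCCCC(=O)OC\C(=C/C=C/C(C)=C/C=C/C=C(C)/C=C/C=C(C)/C=C/[C@H]1C(C)=C[C@H](O)CC1(C)C)C(=O)CC1=C(C)C[C@@H](O)CC1(C)C | target

Total step count: 17
Longest linear sequence: 9 steps (15 to 29, steps 9–17). The left branch from 1 needs 7 steps to 29, and the C6 iodo-dienal branch adds 2.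

Steps most likely to fail

Step 17. Three processes could spoil the union. Oxygen nucleophiles may intercept the eta-3 polyenylpalladium intermediate. Palladium hydride may re-add, with loss of alkene geometry. Zerovalent palladium may slowly ionise the allylic laurate. The fallback sets out from 27 and 14 and returns at 29. Aldehyde 27 is treated with Bu3SnCHBr2, CrCl2 and LiI in DMF (Takai-type stannyl-olefination) to give (1R,4R)-4-[(1E,3E,5E,7E,9E)-3,7-dimethyl-10-(tributylstannyl)deca-1,3,5,7,9-pentaen-1-yl]-3,5,5-trimethylcyclohex-2-en-1-ol F1. This stannane is joined to 14 with monovalent copper thiophene-2-carboxylate, Cu(O2CC4H3S), in NMP at 0 °C. That palladium-free Stille-type coupling is stereoretentive at both carbons and cannot ionise the allylic ester.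

Step 3. Cationic 1,2-methyl migration from the gem-dimethyl carbon, proton loss toward C7 instead of C5, or Lewis-acid cleavage of the silyl ether could occur. The fallback sets out from 3 and returns at 6. A concerted carbonyl-ene reaction with paraformaldehyde and Me2AlCl gives 2-[(4R)-4-(tert-butyldimethylsilyloxy)-2,6,6-trimethylcyclohex-1-en-1-yl]ethanol F2. Dess–Martin oxidation gives [(4R)-4-(tert-butyldimethylsilyloxy)-2,6,6-trimethylcyclohex-1-en-1-yl]acetaldehyde F3. Addition of vinylmagnesium bromide gives 1-[(4R)-4-(tert-butyldimethylsilyloxy)-2,6,6-trimethylcyclohex-1-en-1-yl]but-3-en-2-ol F4, and a second Dess–Martin oxidation gives 6.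

Step 6. Addition to the deactivated dienal may be sluggish, and amine-induced dimerisation of the vinyl ketone may compete. The fallback sets out from 6 and 10 and returns at 11. Conjugate addition of Me2AlSePh to 6 at −78 °C forms an aluminium enolate that is trapped by 10 in an aldol reaction. The product is (5E,7E)-1-[(4R)-4-(tert-butyldimethylsilyloxy)-2,6,6-trimethylcyclohex-1-en-1-yl]-4-hydroxy-8-iodo-7-methyl-3-[(phenylselanyl)methyl]octa-5,7-dien-2-one F5. Oxidation with H2O2 and pyridine at 0 °C, followed by selenoxide syn-elimination, gives 11.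

Further compounds
F1 | step 17 | (1R,4R)-4-[(1E,3E,5E,7E,9E)-3,7-dimethyl-10-(tributylstannyl)deca-1,3,5,7,9-pentaen-1-yl]-3,5,5-trimethylcyclohex-2-en-1-ol | CCCC[Sn](CCCC)(CCCC)/C=C/C=C(C)/C=C/C=C(C)/C=C/[C@H]1C(C)=C[C@H](O)CC1(C)C
F2 | step 3 | 2-[(4R)-4-(tert-butyldimethylsilyloxy)-2,6,6-trimethylcyclohex-1-en-1-yl]ethanol | OCCC1=C(C)C[C@@H](O[Si](C)(C)C(C)(C)C)CC1(C)C
F3 | step 3 | [(4R)-4-(tert-butyldimethylsilyloxy)-2,6,6-trimethylcyclohex-1-en-1-yl]acetaldehyde | O=CCC1=C(C)C[C@@H](O[Si](C)(C)C(C)(C)C)CC1(C)C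
F4 | step 3 | 1-[(4R)-4-(tert-butyldimethylsilyloxy)-2,6,6-trimethylcyclohex-1-en-1-yl]but-3-en-2-ol | C=CC(O)CC1=C(C)C[C@@H](O[Si](C)(C)C(C)(C)C)CC1(C)C
F5 | step 6 | (5E,7E)-1-[(4R)-4-(tert-butyldimethylsilyloxy)-2,6,6-trimethylcyclohex-1-en-1-yl]-4-hydroxy-8-iodo-7-methyl-3-[(phenylselanyl)methyl]octa-5,7-dien-2-one | O=C(CC1=C(C)C[C@@H](O[Si](C)(C)C(C)(C)C)CC1(C)C)C(C[Se]c1ccccc1)C(O)/C=C/C(C)=C/I
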